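The acetoxy-bearing cyclohexane, ring C (C6, C11, C12, C14, C15, C16; locants below), is cut at C14–C16 by deleting C15. The resulting isotwistane ketone, with a five-membered ring C6–C11–C12–C14–C16, arises together with the bicyclo[2.2.2]octane from an intramolecular double Michael reaction of a cyclohexenone carrying a tigloylmethyl arm. The key step puts C15 back: Lewis-acid-promoted diazoalkane homologation of the C14 ketone, C16 migrating with retention. It exploits C14 being flanked by quaternary C12 and enolisable C16: the C16 methyl is fixed exo in the strained five-membered ketone and becomes the axial, no longer epimerisable methyl of the six-membered ring.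

Key step: step 8

Remark: locants are those of the target, C1H2=C2H–C3(OH)(CH3)–C4H2–C5H2–C6; ring A = C6–C7–C8–C9(=O)–C10–C11; the bridge C12(CH3)–C13H(CH3) joins C11 to C8; ring C = C6–C11–C12–C14(OAc)–C15–C16(CH3); compounds 1, 2, 7 and 10 (pure E isomer) are taken as purchasable.

Step 1
Reactants: 1 3-ethoxycyclohex-2-en-1-one; 2 (4-bromobut-1-yn-1-yl)trimethylsilane
Product: 5 3-[4-(trimethylsilyl)but-3-yn-1-yl]cyclohex-2-en-1-one, via Grignard reagent 3 (not isolated), via tertiary carbinol adduct 4 (not isolated)
Conditions: Mg, THF, rt; then 1, 0 °C; then 1 M HCl, rt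
Reagents that add atoms: water, O
Why: Stork–Danheiser sequence, in which the Grignard reagent adds 1,2 to the vinylogous ester and acid hydrolysis of the enol ether with loss of water transposes the enone; no stereocenter is formed.

Step 2
Reactants: 5 3-[4-(trimethylsilyl)but-3-yn-1-yl]cyclohex-2-en-1-one
Product: 6 (S)-3-[4-(trimethylsilyl)but-3-yn-1-yl]cyclohex-2-en-1-ol
Conditions: (R)-2-methyl-CBS-oxazaborolidine (10 mol%), catecholborane, toluene, −78 °C
Reagents that add atoms: none
Why: Corey–Bakshi–Shibata reduction, in which the carbonyl binds anti to the alkenyl (large) substituent so that the (R)-catalyst should give the (S)-allylic alcohol at C10.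

Step 3
Reactants: 6 (S)-allylic alcohol; 7 1,1-dimethoxy-N,N-dimethylethan-1-amine
Product: 9 2-{(1R)-1-[4-(trimethylsilyl)but-3-yn-1-yl]cyclohex-2-en-1-yl}-N,N-dimethylacetamide, via ketene N,O-acetal 8 (not isolated)
Conditions: xylenes, 140 °C
Reagents that add atoms: none
Why: Eschenmoser–Claisen rearrangement, in which the suprafacial [3,3] shift of 8 through a chair-like transition state transfers the C10–O configuration to the new quaternary C6 and moves the alkene to C10=C11.

Step 4
Reactants: 9 amide; 10 (E)-2-bromobut-2-ene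
Product: 12 (E)-3-methyl-1-{(1R)-1-[4-(trimethylsilyl)but-3-yn-1-yl]cyclohex-2-en-1-yl}pent-3-en-2-one, via vinyllithium 11 (not isolated)
Conditions: 10, t-BuLi (2 equiv), Et2O, −78 °C; then 9, −78 → 0 °C; aq NH4Cl
Reagents that add atoms: none
Why: Bromine–lithium exchange proceeds with retention of the geometry and the vinyllithium adds once to the tertiary amide (acyl substitution through a stable tetrahedral adduct that collapses on work-up), giving the tigloyl ketone.

Step 5
Reactants: 12 tigloyl ketone
Product: 13 (S)-4-[(E)-3-methyl-2-oxopent-3-en-1-yl]-4-[4-(trimethylsilyl)but-3-yn-1-yl]cyclohex-2-en-1-one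
Conditions: Rh2(cap)4 (dirhodium tetracaprolactamate, 1 mol%), t-BuOOH, K2CO3, CH2Cl2, rt
Reagents that add atoms: tert-butyl hydroperoxide, CC(C)(C)OO
Why: Radical allylic oxidation (tert-butylperoxyl chain) can only occur at C9, the single allylic methylene of the ring because C6 is quaternary, and the electron-poor tigloyl alkene and the silylalkyne should react more slowly.

Step 6
Reactants: 13 cyclohexenone
Product: 15 isotwistane ketone with C9 triisopropylsilyl enol ether, via tricyclic lithium enolate 14 (not isolated)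
Conditions: LiHMDS (1.1 equiv), THF, −78 → 0 °C; then TIPSOTf, −78 °C → rt
Reagents that add atoms: triisopropylsilyl trifluoromethanesulfonate, CC(C)[Si](C(C)C)(C(C)C)OS(=O)(=O)C(F)(F)F
Why: Intramolecular double Michael reaction (anionic formal [4+2]), in which the cross-conjugated C8 enolate adds to C13 and the resulting C12 enolate closes onto C11; the arm on C6 fixes the face, the E geometry should place the C12 and C13 methyls both on the C9 side as in a suprafacial cycloaddition, and O-silylation of the C9 enolate differentiates the two carbonyls and blocks retro-Michael opening.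

Step 7
Reactants: 15 isotwistane ketone
Product: 17 C16-exo-methyl isotwistane ketone, via C14 lithium enolate 16 (not isolated)
Conditions: LDA, THF, −78 °C; MeI, −78 → −20 °C
Reagents that add atoms: iodomethane, CI
Why: Enolate alkylation, in which C16 is the only enolisable position of the C14 ketone (C12 is quaternary) and iodomethane should approach from the convex exo face away from C7 and C13 of the cage, setting the C16 methyl exo (also the thermodynamically preferred epimer).

Step 8
Reactants: 17 C16-exo-methyl isotwistane ketone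
Product: 19 ring-C ketone with terminal alkyne, via alpha-silyl ketone 18 (not isolated)
Conditions: TMSCHN2 (hexanes), Me3Al, CH2Cl2, −78 → −20 °C; then K2CO3, MeOH, rt
Reagents that add atoms: (trimethylsilyl)diazomethane, C[Si](C)(C)C=[N+]=[N-]
Why: Me3Al activates the C14 carbonyl, the diazoalkane carbon adds from the exo face and the β-oxido diazonium loses N2 with a 1,2-shift of C16 from C14 to the new carbon C15, giving α-silyl ketone 18, after which methanolysis removes the C15 and alkynyl silyl groups. The closest known reaction type is the organoaluminium-promoted homologation of ketones with trimethylsilyldiazomethane (Tiffeneau–Demjanov-type ring expansion). No new ring is closed: the five-membered ring C6–C11–C12–C14–C16 is enlarged to the six-membered ring C by a 1,2-carbon shift, which also releases the strain of the isotwistane. No lasting stereocenter is created; C16 migrates with retention, so its exo methyl becomes the axial methyl of ring C, and C15 ends as CH2. Regioselectivity (C16 rather than C12) should follow from the usual preference for migration of the less substituted carbon, reinforced by the silyl group avoiding quaternary C12 in the anti-periplanar conformer; chemoselectivity rests on C9 being masked as the silyl enol ether, and the bulky α-silyl group should prevent a second insertion.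

Step 9
Reactants: 19 ring-C ketone
Product: 20 equatorial C14 alcohol
Conditions: SmI2, H2O, Et3N, THF, rt
Reagents that add atoms: none
Why: Single-electron (ketyl) reduction followed by protonation should give the more stable equatorial C14–OH, because the axial epimer would be syn-diaxial to the C16 methyl; the alkyne and the silyl enol ether are inert.

Step 10
Reactants: 20 equatorial C14 alcohol
Product: 22 (E)-allylic alcohol, via alkenylalane 21 (not isolated)
Conditions: Me3Al, Cp2ZrCl2, CH2Cl2, 0 °C → rt; then n-BuLi, (CH2O)n, THF, −78 °C → rt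
Reagents that add atoms: trimethylaluminium, C[Al](C)C; formaldehyde (from paraformaldehyde), C=O
Why: Negishi zirconium-catalysed carboalumination adds Me–Al syn (methyl to C3, aluminium to C2) and the derived alanate is hydroxymethylated with retention, giving the (E)-trisubstituted allylic alcohol while the C14 hydroxyl is carried as its aluminium alkoxide.

Step 11
Reactants: 22 (E)-allylic alcohol
Product: 23 (2S,3S)-epoxy alcohol
Conditions: Ti(OiPr)4 (10 mol%), L-(+)-diethyl tartrate, t-BuOOH, 4 Å MS, CH2Cl2, −20 °C
Reagents that add atoms: tert-butyl hydroperoxide, CC(C)(C)OO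
Why: Sharpless asymmetric epoxidation, in which reagent control with L-(+)-diethyl tartrate should deliver oxygen to the face of the (E)-allylic alcohol that gives the (2S,3S)-epoxide and so fixes C3; the distant C14 hydroxyl and the enol ether are not directed.

Step 12
Reactants: 23 epoxy alcohol
Product: 24 epoxy iodide
Conditions: PPh3, imidazole, I2, CH2Cl2, 0 °C
Reagents that add atoms: iodine, II
Why: Appel-type iodination (Garegg–Samuelsson conditions) converts the primary epoxy alcohol into the iodide by SN2 at C1; the hindered secondary C14–OH should not react and no stereocenter is touched.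

Step 13
Reactants: 24 epoxy iodide
Product: 25 (3S)-tertiary allylic alcohol
Conditions: Zn dust, EtOH, reflux
Reagents that add atoms: none
Why: Zinc insertion into the C–I bond followed by β-elimination opens the epoxide (reductive elimination of a 2,3-epoxy iodide), giving the vinyl carbinol with the C3–O bond, and hence the S configuration, intact.

Step 14
Reactants: 25 diol
Product: 26 C14 acetate
Conditions: Ac2O, pyridine, DMAP (cat.), CH2Cl2, rt
Reagents that add atoms: acetic anhydride, CC(=O)OC(C)=O
Why: DMAP-catalysed acylation should esterify the secondary equatorial C14–OH while the tertiary allylic C3–OH is too hindered to react under these conditions.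

Step 15
Reactants: 26 C14 acetate
Product: 27 target CNP0281208.1
Conditions: TBAF, AcOH, THF, 0 °C
Reagents that add atoms: none
Why: Buffered fluoride cleaves the silyl enol ether and protonation at C10 (a CH2, no new stereocenter) releases the C9 ketone without touching the acetate or the tertiary allylic alcohol.

Compound list
1 | 3-ethoxycyclohex-2-en-1-one | CCOC1=CC(=O)CCC1 | starting material
2 | (4-bromobut-1-yn-1-yl)trimethylsilane | C[Si](C)(C)C#CCCBr | starting material
3 | [4-(trimethylsilyl)but-3-yn-1-yl]magnesium bromide | C[Si](C)(C)C#CCC[Mg]Br | intermediate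
4 | 3-ethoxy-1-[4-(trimethylsilyl)but-3-yn-1-yl]cyclohex-2-en-1-ol (racemic, present as its magnesium alkoxide) | CCOC1=CC(O)(CCC#C[Si](C)(C)C)CCC1 | intermediate
5 | 3-[4-(trimethylsilyl)but-3-yn-1-yl]cyclohex-2-en-1-one | O=C1C=C(CCC#C[Si](C)(C)C)CCC1 | intermediate
6 | (S)-3-[4-(trimethylsilyl)but-3-yn-1-yl]cyclohex-2-en-1-ol | O[C@@H]1C=C(CCC#C[Si](C)(C)C)CCC1 | intermediate
7 | 1,1-dimethoxy-N,N-dimethylethan-1-amine (N,N-dimethylacetamide dimethyl acetal) | COC(C)(OC)N(C)C | starting material
8 | N,N-dimethyl-1-{[(1S)-3-[4-(trimethylsilyl)but-3-yn-1-yl]cyclohex-2-en-1-yl]oxy}ethen-1-amine (ketene N,O-acetal) | C=C(N(C)C)O[C@@H]1C=C(CCC#C[Si](C)(C)C)CCC1 | intermediate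
9 | 2-{(1R)-1-[4-(trimethylsilyl)but-3-yn-1-yl]cyclohex-2-en-1-yl}-N,N-dimethylacetamide | C[Si](C)(C)C#CCC[C@@]1(C=CCCC1)CC(=O)N(C)C | intermediate
10 | (E)-2-bromobut-2-ene | Br/C(C)=C/C | starting material
11 | (Z)-but-2-en-2-yllithium | [Li]/C(C)=C/C | intermediate
12 | (E)-3-methyl-1-{(1R)-1-[4-(trimethylsilyl)but-3-yn-1-yl]cyclohex-2-en-1-yl}pent-3-en-2-one | C[Si](C)(C)C#CCC[C@@]1(C=CCCC1)CC(=O)/C(C)=C/C | intermediate
13 | (S)-4-[(E)-3-methyl-2-oxopent-3-en-1-yl]-4-[4-(trimethylsilyl)but-3-yn-1-yl]cyclohex-2-en-1-one | C[Si](C)(C)C#CCC[C@@]1(C=CC(=O)CC1)CC(=O)/C(C)=C/C | intermediate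
14 | lithium C9 enolate of the tricyclic (isotwistane) diketone: bicyclo[2.2.2]octene C6–C7–C8–C9(OLi)=C10–C11–C12–C13 bridged from C6 to C12 by C16H2–C14(=O); C12-Me and C13-Me both on the C9 side | C[Si](C)(C)C#CCC[C@@]12C[C@H]3C(O[Li])=C[C@@H]1[C@](C)([C@@H]3C)C(=O)C2 | intermediate
15 | isotwistane ketone: as 14 with C9–OSi(iPr)3 (C9=C10 enol ether), C14 ketone in the five-membered ring C6–C11–C12–C14–C16H2, CH2CH2C≡C–SiMe3 on C6 | C[Si](C)(C)C#CCC[C@@]12C[C@H]3C(O[Si](C(C)C)(C(C)C)C(C)C)=C[C@@H]1[C@](C)([C@@H]3C)C(=O)C2 | intermediate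
16 | lithium C14 enolate of 15 (C14(OLi)=C16) | C[Si](C)(C)C#CCC[C@@]12C[C@H]3C(O[Si](C(C)C)(C(C)C)C(C)C)=C[C@@H]1[C@](C)([C@@H]3C)C(O[Li])=C2 | intermediate
17 | C16-exo-methyl isotwistane ketone (methyl on the convex face, anti to C7 and C13) | C[Si](C)(C)C#CCC[C@@]12C[C@H]3C(O[Si](C(C)C)(C(C)C)C(C)C)=C[C@@H]1[C@](C)([C@@H]3C)C(=O)[C@H]2C | intermediate
18 | ring-expanded C15-trimethylsilyl ketone (six-membered ring C; C15 epimers) | C[Si](C)(C)C#CCC[C@@]12C[C@H]3C(O[Si](C(C)C)(C(C)C)C(C)C)=C[C@@H]1[C@](C)([C@@H]3C)C(=O)C([Si](C)(C)C)[C@H]2C | intermediate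
19 | ring-C ketone: C14=O, C15H2, axial C16-methyl, C9 triisopropylsilyl enol ether, but-3-ynyl on C6 | C#CCC[C@@]12C[C@H]3C(O[Si](C(C)C)(C(C)C)C(C)C)=C[C@@H]1[C@](C)([C@@H]3C)C(=O)C[C@H]2C | intermediate
20 | equatorial C14 alcohol of 19 (OH trans to the C16 methyl and to the C12 methyl) | C#CCC[C@@]12C[C@H]3C(O[Si](C(C)C)(C(C)C)C(C)C)=C[C@@H]1[C@](C)([C@@H]3C)[C@H](O)C[C@H]2C | intermediate
21 | (E)-alkenyldimethylalane (Al on C2, methyl on C3) with C14–O–AlMe2 | C[Al](C)/C=C(C)/CC[C@@]12C[C@H]3C(O[Si](C(C)C)(C(C)C)C(C)C)=C[C@@H]1[C@](C)([C@@H]3C)[C@H](O[Al](C)C)C[C@H]2C | intermediate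
22 | (E)-allylic alcohol: (E)-5-hydroxy-3-methylpent-3-enyl side chain on C6, C14–OH, C9 silyl enol ether | OC/C=C(C)/CC[C@@]12C[C@H]3C(O[Si](C(C)C)(C(C)C)C(C)C)=C[C@@H]1[C@](C)([C@@H]3C)[C@H](O)C[C@H]2C | intermediate
23 | (2S,3S)-2,3-epoxy alcohol of 22 | OC[C@H]4[C@@](C)(O4)CC[C@@]12C[C@H]3C(O[Si](C(C)C)(C(C)C)C(C)C)=C[C@@H]1[C@](C)([C@@H]3C)[C@H](O)C[C@H]2C | intermediate
24 | (2R,3S)-2,3-epoxy-1-iodide | IC[C@H]4[C@@](C)(O4)CC[C@@]12C[C@H]3C(O[Si](C(C)C)(C(C)C)C(C)C)=C[C@@H]1[C@](C)([C@@H]3C)[C@H](O)C[C@H]2C | intermediate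
25 | diol: (3S)-3-hydroxy-3-methylpent-4-enyl side chain, C14–OH, C9 silyl enol ether | C=C[C@@](C)(O)CC[C@@]12C[C@H]3C(O[Si](C(C)C)(C(C)C)C(C)C)=C[C@@H]1[C@](C)([C@@H]3C)[C@H](O)C[C@H]2C | intermediate
26 | C14 acetate of 25 | C=C[C@@](C)(O)CC[C@@]12C[C@H]3C(O[Si](C(C)C)(C(C)C)C(C)C)=C[C@@H]1[C@](C)([C@@H]3C)[C@H](OC(C)=O)C[C@H]2C | intermediate
27 | CNP0281208.1: C9 ketone, equatorial C14 acetate, axial C16 methyl, (3S)-3-hydroxy-3-methylpent-4-enyl on C6 | C=C[C@@](C)(O)CC[C@@]12C[C@H]3C(=O)C[C@@H]1[C@](C)([C@@H]3C)[C@H](OC(C)=O)C[C@H]2C | target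

Total step count: 15. Longest linear sequence: 15 steps (from 1 and 2 to 27).

Steps most likely to fail

Step 8 (key step). What may go wrong: migration of the quaternary carbon C12 instead of C16 during nitrogen loss, or Lewis-acid-induced loss of the C9 silyl enol ether followed by insertion next to C9. The fallback sets out from 15 and comes back at 19; it inserts the carbon before the methyl group is present, so that only a CH2 competes with C12 in the migration. Compound 15 with TMSCHN2 and Me3Al in CH2Cl2 gives the ring-expanded α-silyl ketone without C16 methyl F1, which dilute HCl in THF at 0 °C protodesilylates to the ring-C ketone without C16 methyl F2. LDA and TMSCl give its C14=C15 trimethylsilyl enol ether F3, and Pd(OAc)2 in MeCN (Saegusa–Ito oxidation) gives the C15=C16 enone F4. Me2CuLi should add axially from the convex face, anti to C7, to give the C16-methyl ketone still carrying the alkynylsilane F5, and K2CO3 in MeOH then leads to 19.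

Step 6. What may go wrong: deprotonation at C16 of the arm instead of C8, or a stepwise closure in which the second Michael addition is slow and the C13 configuration is not relayed from the E alkene. The fallback sets out from 13 and comes back at 15. Kinetic enolate trapping (LiHMDS, TIPSOTf, THF, −78 °C) gives the cross-conjugated 2-silyloxy-1,3-diene F6, and heating in toluene (sealed tube, about 180 °C) effects a concerted intramolecular Diels–Alder reaction, suprafacial on the tigloyl alkene, that gives 15 directly.

Step 9. What may go wrong: hydrogen delivery under kinetic control from the wrong face, giving the axial C14 alcohol. The fallback sets out from 19 and comes back at 20. Hydride reduction (LiAlH4, THF, 0 °C) is run without regard to selectivity and may give the axial C14 epimer F7 beside 20. Meerwein–Ponndorf–Verley/Oppenauer equilibration (Al(OiPr)3, catalytic acetone, iPrOH–toluene, reflux) should then converge on the equatorial alcohol 20 under thermodynamic control.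

Further compounds
F1 | step 8 | ring-expanded C15-trimethylsilyl ketone without C16 methyl | C[Si](C)(C)C#CCC[C@@]12C[C@H]3C(O[Si](C(C)C)(C(C)C)C(C)C)=C[C@@H]1[C@](C)([C@@H]3C)C(=O)C([Si](C)(C)C)C2
F2 | step 8 | ring-C ketone without C16 methyl (alkynylsilane retained) | C[Si](C)(C)C#CCC[C@@]12C[C@H]3C(O[Si](C(C)C)(C(C)C)C(C)C)=C[C@@H]1[C@](C)([C@@H]3C)C(=O)CC2
F3 | step 8 | C14=C15 trimethylsilyl enol ether of F2 | C[Si](C)(C)C#CCC[C@@]12C[C@H]3C(O[Si](C(C)C)(C(C)C)C(C)C)=C[C@@H]1[C@](C)([C@@H]3C)C(O[Si](C)(C)C)=CC2
F4 | step 8 | C15=C16 enone | C[Si](C)(C)C#CCC[C@@]12C[C@H]3C(O[Si](C(C)C)(C(C)C)C(C)C)=C[C@@H]1[C@](C)([C@@H]3C)C(=O)C=C2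
F5 | step 8 | C16-methyl ring-C ketone with alkynylsilane | C[Si](C)(C)C#CCC[C@@]12C[C@H]3C(O[Si](C(C)C)(C(C)C)C(C)C)=C[C@@H]1[C@](C)([C@@H]3C)C(=O)C[C@H]2C
F6 | step 6 | cross-conjugated 2-(triisopropylsilyloxy)cyclohexa-1,3-diene of 13 (C8=C9(OSi)–C10=C11) | C[Si](C)(C)C#CCC[C@@]1(C=CC(O[Si](C(C)C)(C(C)C)C(C)C)=CC1)CC(=O)/C(C)=C/C
F7 | step 9 | axial C14 alcohol (C14 epimer of 20) | C#CCC[C@@]12C[C@H]3C(O[Si](C(C)C)(C(C)C)C(C)C)=C[C@@H]1[C@](C)([C@@H]3C)[C@@H](O)C[C@H]2C
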